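Atoms are numbered as in guaianolides: ring A C1–C5, ring B C1, C5–C10, lactone C12(=O)–O–C8, ether oxygen between C5 and C11. Ring A is cut at C1–C2 and C4–C5: in ring B, C5 is a ketone carbon and C1 its α-carbon, while C2–C3–C4 is a β-silyl acryloylsilane. One Brook-rearrangement-mediated [3+2] annulation of the regio-defined cycloheptanone enolate forms both bonds and sets C1. The resulting β-hydroxysilane later fixes the C4=C5 alkene, whose epoxide is opened by the C11 hydroxyl to set C4 and C5 and close the ether ring. The precursor is the trimethylsilyl enol ether of a bicyclic acetal ketone. C8, set by catalysis, relays every other stereocentre.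

Key step: step 11

Remark: the acetal carbon in 5–9 and 15–17 and the lactol carbon in 18 are epimer mixtures (left open in the SMILES) that converge at lactone 19.

Step 1
Reactants: 1 cyclohepta-1,3-diene
Product: 2 6,7-dioxabicyclo[3.2.2]non-8-ene (meso endoperoxide)
Conditions: O2, tetraphenylporphyrin (cat.), visible light, CH2Cl2, 0 °C
Reagents that add atoms: dioxygen, O=O
Why: Singlet oxygen adds to the cyclic s-cis diene in a [4+2] cycloaddition (photooxygenation), and the meso product needs no stereocontrol.

Step 2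
Reactants: 2 6,7-dioxabicyclo[3.2.2]non-8-ene
Product: 3 (R)-4-hydroxycyclohept-2-en-1-one
Conditions: cinchona-alkaloid-derived tertiary amine (10 mol%, the pseudo-enantiomer that leads to the R alcohol), CH2Cl2, rt
Reagents that add atoms: none
Why: Kornblum–DeLaMare rearrangement under chiral-base catalysis, in which removal of one enantiotopic bridgehead proton desymmetrises the meso peroxide and sets C8, the only stereocentre set by a catalyst.

Step 3
Reactants: 3 (R)-4-hydroxycyclohept-2-en-1-one; 4 ethyl vinyl ether
Product: 5 (4R)-4-(2-bromo-1-ethoxyethoxy)cyclohept-2-en-1-one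
Conditions: N-bromosuccinimide, CH2Cl2, −40 → 0 °C
Reagents that add atoms: N-bromosuccinimide, O=C1CCC(=O)N1Br
Why: Bromoacetalisation (bromoetherification of the electron-rich vinyl ether with the alcohol as nucleophile) installs the Ueno–Stork radical precursor and protects the hydroxyl without touching C8.

Step 4
Reactants: 5 (4R)-4-(2-bromo-1-ethoxyethoxy)cyclohept-2-en-1-one
Product: 7 (4R)-4-(2-bromo-1-ethoxyethoxy)cyclohepta-2,6-dien-1-one, via silyl dienol ether 6 (not isolated)
Conditions: LiN(iPr)2, Me3SiCl, THF, −78 °C; then Pd(OAc)2 (10 mol%), O2 (1 atm), DMSO, rt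
Reagents that add atoms: none
Why: Kinetic α'-deprotonation and silylation followed by Saegusa–Ito dehydrogenation adds the second enone (C1=C10); only the C1 side has α-hydrogens, so the regiochemistry is fixed, and base-free conditions avoid loss of the C8 alkoxy group.

Step 5
Reactants: 7 (4R)-4-(2-bromo-1-ethoxyethoxy)cyclohepta-2,6-dien-1-one
Product: 8 cis-fused acetal enone (3aS,8aR)-2-ethoxy-2,3,3a,4,8,8a-hexahydro-5H-cyclohepta[b]furan-5-one
Conditions: Bu3SnH (slow addition), AIBN (cat.), benzene, 80 °C
Reagents that add atoms: none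
Why: Ueno–Stork 5-exo-trig radical cyclisation of the bromoacetal onto the β-carbon (C7) of the neighbouring enone, where the two-atom tether from the C8 oxygen forces the cis ring fusion that sets C7 and the remote C1=C10 enone is left intact.

Step 6
Reactants: 8 cis-fused acetal enone
Product: 9 trimethylsilyl enol ether of the 10-methyl ketone (C1=C5 enol ether; C10 methyl trans to the C8 oxygen)
Conditions: MeMgBr, CuBr·SMe2 (5 mol%), Me3SiCl, HMPA, THF, −78 °C
Reagents that add atoms: methylmagnesium bromide, C[Mg]Br; chlorotrimethylsilane, C[Si](C)(C)Cl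
Why: Copper-catalysed conjugate addition with in situ silylation, in which methyl should enter C10 on the convex face anti to the cis-fused oxolane and the enolate is trapped regiospecifically toward C1.

Step 7
Reactants: 10 but-2-yn-1-ol
Product: 11 tert-butyl(but-2-yn-1-yloxy)dimethylsilane
Conditions: t-BuMe2SiCl, imidazole, DMF, rt
Reagents that add atoms: tert-butyldimethylsilyl chloride, CC(C)(C)[Si](C)(C)Cl
Why: Standard silylation of a primary alcohol.

Step 8
Reactants: 11 tert-butyl(but-2-yn-1-yloxy)dimethylsilane
Product: 12 racemic 1-(tert-butyldimethylsilyl)but-2-yn-1-ol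
Conditions: t-BuLi, THF, −78 → −40 °C; then H2O
Reagents that add atoms: none
Why: Retro-[1,2]-Brook rearrangement, in which propargylic α-oxy lithiation is followed by O-to-C silyl migration driven by formation of the lithium alkoxide.

Step 9
Reactants: 12 1-(tert-butyldimethylsilyl)but-2-yn-1-ol
Product: 13 1-(tert-butyldimethylsilyl)but-2-yn-1-one
Conditions: Dess–Martin periodinane, CH2Cl2, rt
Reagents that add atoms: none
Why: Dess–Martin oxidation of the α-hydroxysilane gives the alkynoyl silane under neutral conditions that avoid Brook-type cleavage.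

Step 10
Reactants: 13 1-(tert-butyldimethylsilyl)but-2-yn-1-one
Product: 14 (E)-1-(tert-butyldimethylsilyl)-3-(dimethylphenylsilyl)but-2-en-1-one
Conditions: PhMe2Si–B(pin), CuCl (5 mol%), NaOt-Bu (10 mol%), PPh3 (5 mol%), MeOH, THF, 0 °C
Reagents that add atoms: (dimethylphenylsilyl)boronic acid pinacol ester, CC1(C)OB(OC1(C)C)[Si](C)(C)c1ccccc1
Why: Copper-catalysed conjugate silylation (protosilylation) of the ynone by syn addition of silicon and hydrogen puts silicon on the β-carbon that becomes C4; the alkene geometry has no consequence later.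

Step 11
Reactants: 9 trimethylsilyl enol ether; 14 β-silyl acryloylsilane
Product: 16 tricyclic cyclopentenol (C2=C3 enol tert-butyldimethylsilyl ether; C4 with methyl and dimethylphenylsilyl; tertiary C5–OH cis to H1), via lithium enolate 15 (not isolated)
Conditions: MeLi (1.0 equiv), THF, 0 °C; then −78 °C, 14, warm to −30 °C; H2O
Reagents that add atoms: none
Why: MeLi cleaves the silyl enol ether to the regio-defined lithium enolate 15, whose C1 adds to the acylsilane carbonyl C2; the α-silyl alkoxide undergoes a [1,2]-Brook rearrangement to a siloxy-allyl anion stabilised at C4 by the dimethylphenylsilyl group, and C4 then attacks the C5 ketone. The closest known reaction type is the Brook-rearrangement-mediated [3+2] annulation of β-silyl acryloylsilanes with ketone lithium enolates. Ring A closes by 5-exo-trig addition of the allyl anion terminus to the carbonyl, and the short tether should give the cis-fused bicyclo[5.3.0] system. C1 is controlled by the adjacent C10 stereocentre (attack anti to the methyl group), C5 by the cis ring closure, and C4 by the preference of the silyl group for the convex face; C4 and C5 are erased in step 13. The step needs 1,2- rather than 1,4-addition to the acylsilane and a saturated C6 side of the ketone so that no seven-membered annulation competes; the β,β-disubstitution of 14 and the sp3 C6/C7 of the enolate secure both.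

Step 12
Reactants: 16 tricyclic cyclopentenol
Product: 17 C2–C3 dihydro compound (secondary C2 silyl ether cis to C10 and trans to H1)
Conditions: H2 (1 atm), [Ir(cod)(PCy3)(py)]PF6 (5 mol%), CH2Cl2, rt
Reagents that add atoms: none
Why: Hydroxyl-directed homogeneous hydrogenation of the silyl enol ether, in which the iridium centre binds the C5 hydroxyl and delivers hydrogen on the convex face, sets C2 with the silyloxy group cis to C10 (inverted in step 20).

Step 13
Reactants: 17 C2–C3 dihydro compound
Product: 18 lactol with the C4=C5 alkene (ring A cyclopentene; C2 silyl ether)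
Conditions: TsOH·H2O (cat.), THF/H2O, rt
Reagents that add atoms: water, O
Why: Acid-mediated Peterson elimination of the tertiary β-hydroxysilane places the alkene at C4=C5 whatever the C4/C5 configuration, and the same acid hydrolyses the ethyl acetal to the lactol while the hindered secondary silyl ether should survive.

Step 14
Reactants: 18 lactol
Product: 19 lactone (8,12-olide; C11 is CH2)
Conditions: Pr4N[RuO4] (5 mol%), N-methylmorpholine N-oxide, 4 Å MS, CH2Cl2, rt
Reagents that add atoms: none
Why: Ley–Griffith oxidation of the lactol to the γ-lactone, with no other free hydroxyl present and the alkene inert.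

Step 15
Reactants: 19 lactone
Product: 21 11-hydroxy lactone (hydroxyl on the convex face, cis to H7), via potassium enolate 20 (not isolated)
Conditions: KN(SiMe3)2, THF, −78 °C; 2-(phenylsulfonyl)-3-phenyloxaziridine; H2O
Reagents that add atoms: 2-(phenylsulfonyl)-3-phenyloxaziridine, O=S(=O)(N1OC1c1ccccc1)c1ccccc1
Why: Electrophilic α-hydroxylation of the lactone enolate by the N-sulfonyloxaziridine; the C11 configuration formed here does not matter because C11 is enolised again in step 16.

Step 16
Reactants: 21 11-hydroxy lactone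
Product: 23 11,13-diol (C11 hydroxyl on the concave face next to C6; CH2OH exo), via dilithium enediolate 22 (not isolated)
Conditions: LiN(iPr)2 (2.5 equiv), THF, −78 °C; CH2O (gas); H2O
Reagents that add atoms: formaldehyde, C=O
Why: Aldol reaction of the enediolate with formaldehyde on the convex face of the cis-fused lactone places C13 exo and leaves the C11 oxygen on the concave face, which is the configuration needed for the ether ring.

Step 17
Reactants: 23 11,13-diol
Product: 24 13-acetate
Conditions: Ac2O, pyridine, CH2Cl2, 0 °C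
Reagents that add atoms: acetic anhydride, CC(=O)OC(C)=O
Why: Selective acetylation of the primary alcohol, the tertiary α-hydroxy lactone hydroxyl being too hindered to react.

Step 18
Reactants: 24 13-acetate
Product: 26 tetracyclic 2-epi silyl ether (target skeleton with the C2 silyloxy group trans to H1), via epoxide 25 (not isolated)
Conditions: mCPBA, CH2Cl2, 0 °C; then camphorsulfonic acid (cat.), rt
Reagents that add atoms: 3-chloroperbenzoic acid, OOC(=O)c1cccc(Cl)c1
Why: Prilezhaev epoxidation of the electron-rich tetrasubstituted alkene on the face of H1 (opposite ring B and the C2 silyloxy group), then acid-catalysed 5-exo-tet opening at C5 by the C11 hydroxyl with inversion, sets C5 (ether oxygen anti to the epoxide) and C4 (hydroxyl kept from the epoxide, trans to the ether oxygen).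

Step 19
Reactants: 26 tetracyclic 2-epi silyl ether
Product: 27 2-epi alcohol
Conditions: HF·pyridine, THF, 0 °C → rt
Reagents that add atoms: none
Why: Fluoride-mediated desilylation of the secondary silyl ether, with acetate, lactone and tertiary alcohol stable.

Step 20
Reactants: 27 2-epi alcohol; 28 tiglic acid
Product: 29 CNP0112086.1
Conditions: PPh3, DIAD, toluene, 0 °C → rt
Reagents that add atoms: none
Why: Mitsunobu esterification with inversion at C2 places the tiglate cis to H1, and the tertiary C4 hydroxyl does not react.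

Compound list
1 | cyclohepta-1,3-diene | C1=CC=CCCC1 | starting material
2 | 6,7-dioxabicyclo[3.2.2]non-8-ene (meso) | C1=C[C@@H]2CCC[C@H]1OO2 | intermediate
3 | (R)-4-hydroxycyclohept-2-en-1-one | O=C1C=C[C@H](O)CCC1 | intermediate
4 | ethyl vinyl ether | C=COCC | starting material
5 | (4R)-4-(2-bromo-1-ethoxyethoxy)cyclohept-2-en-1-one | O=C1C=C[C@H](OC(OCC)CBr)CCC1 | intermediate
6 | 5-(2-bromo-1-ethoxyethoxy)-2-(trimethylsilyloxy)cyclohepta-1,3-diene, carbinol carbon as in 5 | C[Si](C)(C)OC1=CCC[C@@H](OC(OCC)CBr)C=C1 | intermediate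
7 | (4R)-4-(2-bromo-1-ethoxyethoxy)cyclohepta-2,6-dien-1-one | O=C1C=C[C@H](OC(OCC)CBr)CC=C1 | intermediate
8 | (3aS,8aR)-2-ethoxy-2,3,3a,4,8,8a-hexahydro-5H-cyclohepta[b]furan-5-one | O=C1C=CC[C@H]2OC(OCC)C[C@H]2C1 | intermediate
9 | trimethylsilyl enol ether (C1=C5) of the 10-methyl ketone, methyl trans to the C8 oxygen | C[C@H]1C=C(O[Si](C)(C)C)C[C@@H]2CC(OCC)O[C@@H]2C1 | intermediate
10 | but-2-yn-1-ol | CC#CCO | starting material
11 | tert-butyl(but-2-yn-1-yloxy)dimethylsilane | CC#CCO[Si](C)(C)C(C)(C)C | intermediate
12 | racemic 1-(tert-butyldimethylsilyl)but-2-yn-1-ol | CC#CC(O)[Si](C)(C)C(C)(C)C | intermediate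
13 | 1-(tert-butyldimethylsilyl)but-2-yn-1-one | CC#CC(=O)[Si](C)(C)C(C)(C)C | intermediate
14 | (E)-1-(tert-butyldimethylsilyl)-3-(dimethylphenylsilyl)but-2-en-1-one | C/C(=C\C(=O)[Si](C)(C)C(C)(C)C)[Si](C)(C)c1ccccc1 | intermediate
15 | lithium enolate corresponding to 9 | C[C@H]1C=C(O[Li])C[C@@H]2CC(OCC)O[C@@H]2C1 | intermediate
16 | tricyclic cyclopentenol: C2=C3 enol silyl ether, C4 methyl and dimethylphenylsilyl (silyl cis to OH), C5–OH cis to H1, H1 cis to the C10 methyl | C[C@@H]1C[C@H]2OC(OCC)C[C@H]2C[C@]3(O)[C@H]1C(O[Si](C)(C)C(C)(C)C)=C[C@@]3(C)[Si](C)(C)c4ccccc4 | intermediate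
17 | C2–C3 dihydro compound, C2 silyloxy cis to C10 | C[C@@H]1C[C@H]2OC(OCC)C[C@H]2C[C@]3(O)[C@H]1[C@H](O[Si](C)(C)C(C)(C)C)C[C@@]3(C)[Si](C)(C)c4ccccc4 | intermediate
18 | lactol with C4=C5 alkene and C2 silyl ether | C[C@@H]1C[C@H]2OC(O)C[C@H]2CC3=C(C)C[C@@H](O[Si](C)(C)C(C)(C)C)[C@@H]13 | intermediate
19 | 8,12-lactone with C4=C5 alkene and C2 silyl ether | C[C@@H]1C[C@H]2OC(=O)C[C@H]2CC3=C(C)C[C@@H](O[Si](C)(C)C(C)(C)C)[C@@H]13 | intermediate
20 | potassium enolate of 19 | C[C@@H]1C[C@H]2OC(O[K])=C[C@H]2CC3=C(C)C[C@@H](O[Si](C)(C)C(C)(C)C)[C@@H]13 | intermediate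
21 | 11-hydroxy lactone, hydroxyl cis to H7 | C[C@@H]1C[C@H]2OC(=O)[C@H](O)[C@H]2CC3=C(C)C[C@@H](O[Si](C)(C)C(C)(C)C)[C@@H]13 | intermediate
22 | dilithium enediolate of 21 | C[C@@H]1C[C@H]2OC(O[Li])=C(O[Li])[C@H]2CC3=C(C)C[C@@H](O[Si](C)(C)C(C)(C)C)[C@@H]13 | intermediate
23 | 11,13-diol, C11 hydroxyl cis to C6 | C[C@@H]1C[C@H]2OC(=O)[C@](O)(CO)[C@H]2CC3=C(C)C[C@@H](O[Si](C)(C)C(C)(C)C)[C@@H]13 | intermediate
24 | 13-acetate of 23 | C[C@@H]1C[C@H]2OC(=O)[C@](O)(COC(C)=O)[C@H]2CC3=C(C)C[C@@H](O[Si](C)(C)C(C)(C)C)[C@@H]13 | intermediate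
25 | 4,5-epoxide of 24, oxygen on the face of H1 | C[C@@H]1C[C@H]2OC(=O)[C@](O)(COC(C)=O)[C@H]2C[C@@]34O[C@]3(C)C[C@@H](O[Si](C)(C)C(C)(C)C)[C@@H]14 | intermediate
26 | tetracyclic 2-epi tert-butyldimethylsilyl ether | CC(C)(C)[Si](C)(C)O[C@@H]1C[C@@](C)(O)[C@@]23C[C@H]4[C@@H](C[C@@H](C)[C@H]12)OC(=O)[C@@]4(COC(C)=O)O3 | intermediate
27 | tetracyclic 2-epi alcohol | O[C@@H]1C[C@@](C)(O)[C@@]23C[C@H]4[C@@H](C[C@@H](C)[C@H]12)OC(=O)[C@@]4(COC(C)=O)O3 | intermediate
28 | tiglic acid, (E)-2-methylbut-2-enoic acid | C/C=C(\C)C(=O)O | starting material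
29 | CNP0112086.1 | C/C=C(\C)C(=O)O[C@H]1C[C@@](C)(O)[C@@]23C[C@H]4[C@@H](C[C@@H](C)[C@H]12)OC(=O)[C@@]4(COC(C)=O)O3 | target

Total step count: 20. Longest linear sequence: 16 steps (steps 1–6 and 11–20); steps 7–10 make the acylsilane 14.

Steps most likely to fail

Step 11. The Brook rearrangement may stall at the 1,2-adduct, or the crowded allyl anion may be protonated or revert by retro-aldol cleavage instead of closing onto the C5 ketone. The fallback sets out from 9 and comes back at 19. Enolate 15 (from 9 with MeLi) is added to (2-methyl-1,3-dioxolan-2-yl)acetaldehyde; the Zimmerman–Traxler transition state of the cyclic E-enolate should give the anti aldol, the β-hydroxy ketone F1, with the C2 hydroxyl already cis to C10. t-BuMe2SiOTf and 2,6-lutidine give the silyl ether F2. Aqueous acetic acid removes the dioxolane and the ethyl acetal to give the diketone lactol F3. Pr4N[RuO4] with N-methylmorpholine N-oxide gives the diketone lactone F4. An intramolecular McMurry coupling (TiCl3, Zn(Cu), DME, reflux) of the C4 and C5 ketones then forms the C4=C5 alkene and gives 19.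

Step 12. Hydrogenation may be slow at the hindered enol ether, the Lewis-acidic catalyst may hydrolyse it or trigger the Peterson elimination too early, and delivery on the wrong face would give the C2 epimer. The fallback sets out from 16 and comes back at 17. Bu4NF buffered with AcOH cleaves the silyl enol ether to the β-hydroxy ketone F5. LiB(s-Bu)3H should reduce the cyclopentanone from the face opposite the C1–C10 bond and give the diol F6 with the C2 hydroxyl cis to C10. t-BuMe2SiOTf and 2,6-lutidine silylate the secondary hydroxyl and give 17.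

Step 20. The oxyphosphonium salt of the hindered secondary alcohol may form slowly and eliminate toward C3 instead of being displaced. The fallback sets out from 27 and comes back at 29. Dess–Martin oxidation gives the ketone F7. Narasaka–Prasad reduction (Et2BOMe, NaBH4, THF/MeOH, −78 °C) through the boron chelate with the C4 hydroxyl should give the syn-1,3-diol, the C2-epimeric alcohol F8. Yamaguchi esterification with tiglic acid 28 (2,4,6-trichlorobenzoyl chloride, Et3N, DMAP) acylates the secondary hydroxyl with retention and gives 29.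

Further compounds
F1 | step 11 | anti aldol adduct of the C5 ketone with the dioxolane aldehyde (C2 hydroxyl cis to C10) | C[C@@H]1C[C@H]2OC(OCC)C[C@H]2CC(=O)[C@H]1[C@H](O)CC3(C)OCCO3
F2 | step 11 | tert-butyldimethylsilyl ether of F1 | C[C@@H]1C[C@H]2OC(OCC)C[C@H]2CC(=O)[C@H]1[C@H](O[Si](C)(C)C(C)(C)C)CC3(C)OCCO3
F3 | step 11 | diketone lactol (C5 ring ketone and C4 methyl ketone) | C[C@@H]1C[C@H]2OC(O)C[C@H]2CC(=O)[C@H]1[C@H](O[Si](C)(C)C(C)(C)C)CC(C)=O
F4 | step 11 | diketone lactone | C[C@@H]1C[C@H]2OC(=O)C[C@H]2CC(=O)[C@H]1[C@H](O[Si](C)(C)C(C)(C)C)CC(C)=O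
F5 | step 12 | C2 ketone (β-hydroxy ketone) from 16 | C[C@@H]1C[C@H]2OC(OCC)C[C@H]2C[C@]3(O)[C@H]1C(=O)C[C@@]3(C)[Si](C)(C)c4ccccc4
F6 | step 12 | C2,C5 diol, C2 hydroxyl cis to C10 | C[C@@H]1C[C@H]2OC(OCC)C[C@H]2C[C@]3(O)[C@H]1[C@H](O)C[C@@]3(C)[Si](C)(C)c4ccccc4
F7 | step 20 | tetracyclic C2 ketone | O=C1C[C@@](C)(O)[C@@]23C[C@H]4[C@@H](C[C@@H](C)[C@H]12)OC(=O)[C@@]4(COC(C)=O)O3
F8 | step 20 | tetracyclic alcohol with the natural C2 configuration | O[C@H]1C[C@@](C)(O)[C@@]23C[C@H]4[C@@H](C[C@@H](C)[C@H]12)OC(=O)[C@@]4(COC(C)=O)O3
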